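## Retrosynthetic overview

1. The strategy rests on rings A and B. They form a trans-decalin carrying an equatorial oxygen at C3, quaternary C4 (axial C19H2O) and C10, the C9 methine and the exocyclic C8=C17 alkene. This is the substitution pattern of a C19-oxidised farnesyl chain folded chair–chair.
2. The key disconnection cuts C4–C5 and C9–C10 back to the acyclic (3R,4S)-epoxy dienyl allylsilane 22. Ring A closes first and ring B directly after it in one cationic cascade, and loss of silicon fixes C8=C17.
3. The side chain follows the cascade. C11–C12 comes from catalyst-controlled propargylation of the C11 aldehyde (sets C11), C14–C15 from hydroxymethylation, and C13–C16 from carbonylation, which closes the butenolide as the last ring.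
4. Compound 22 comes from geraniol. Terminal cleavage, (Z)-selective olefination and Sharpless epoxidation set C3 and C4. Acetoacetate dianion alkylation forms C6–C7, and coupling of a (Z)-enol triflate with Me3SiCH2MgCl forms C8–C17.

Key step: step 15

**Numbering and abbreviations:** labdane numbering (C1–C20) is used for all compounds, including the acyclic ones. PMB = 4-methoxybenzyl, TBS = tert-butyldimethylsilyl, TES = triethylsilyl, Piv = pivaloyl.

**Remark:** the C8=C9 alkene of 18 and 20–22 is Z by the sequence rule, because O or CH2Si outranks C7. Its carbon chain (C7 to C11) nevertheless runs trans, as in an (E)-farnesyl unit.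

**Assumption:** (R)-TRIP is taken to direct allenylboronates to the Re face of aldehyde 26, as it does with simple aldehydes. This is also the face favoured by the Felkin–Anh model.

## Route

Step 1
Reactants: 1 geraniol
Product: 3 geranyl PMB ether, via sodium geranoxide 2 (not isolated)
Conditions: NaH, THF/DMF, 0 °C; PMBCl, n-Bu4NI (cat.), rt
Reagents that add atoms: 4-methoxybenzyl chloride, COc1ccc(CCl)cc1; sodium hydride, [Na+].[H-] (sodium of 2 only)
Why: Williamson ether synthesis on the primary allylic alkoxide gives an ether that, unlike an ester, survives the hydride reduction of step 5 and can later be removed oxidatively beside an oxirane and a silyl ether.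

Step 2
Reactants: 3 geranyl PMB ether
Product: 4 terminal epoxide of geranyl PMB ether
Conditions: mCPBA (1.0 equiv), CH2Cl2, −20 to 0 °C
Reagents that add atoms: mCPBA, O=C(OO)c1cccc(Cl)c1
Why: Prilezhaev epoxidation goes to the electron-richer isopropylidene alkene because the allylic ether oxygen deactivates the other one; the new centre forms racemic and is destroyed in step 3.

Step 3
Reactants: 4 terminal epoxide
Product: 5 (4E)-6-(PMB-oxy)-4-methylhex-4-enal
Conditions: H5IO6, THF/Et2O, 0 °C
Reagents that add atoms: none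
Why: Periodic acid hydrates the oxirane at its tertiary carbon and cleaves the glycol at once (Malaprade-type cleavage), cutting off acetone and leaving the aldehyde carbon that becomes C3.

Step 4
Reactants: 5 aldehyde; 6 ethyl 2-[bis(2,2,2-trifluoroethoxy)phosphoryl]propanoate
Product: 7 ethyl (2Z,6E)-8-(PMB-oxy)-2,6-dimethylocta-2,6-dienoate
Conditions: 6, KN(SiMe3)2, 18-crown-6, THF, −78 °C; then 5
Reagents that add atoms: phosphonate 6, CCOC(=O)C(C)P(=O)(OCC(F)(F)F)OCC(F)(F)F
Why: In the Still–Gennari variant of the Horner–Wadsworth–Emmons olefination the electron-poor phosphonate with a dissociated potassium ion eliminates under kinetic control, which should give the (Z)-enoate and so place the future C19 carbon cis to the chain.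

Step 5
Reactants: 7 (Z)-enoate
Product: 8 (2Z,6E)-8-(PMB-oxy)-2,6-dimethylocta-2,6-dien-1-ol
Conditions: i-Bu2AlH (2.5 equiv), CH2Cl2, −78 °C; aq. potassium sodium tartrate
Reagents that add atoms: none
Why: 1,2-Reduction of the enoate with i-Bu2AlH gives the allylic alcohol without changing either alkene geometry, and the PMB ether is inert.

Step 6
Reactants: 8 (Z)-allylic alcohol
Product: 9 (2S,3R)-epoxy alcohol (C3 R, C4 S)
Conditions: Ti(OiPr)4 (0.2 equiv), L-(+)-diethyl tartrate (0.24 equiv), t-BuOOH, 4 Å MS, CH2Cl2, −20 °C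
Reagents that add atoms: tert-butyl hydroperoxide, CC(C)(C)OO
Why: In the Sharpless asymmetric epoxidation only the alkene bearing the free allylic hydroxyl is bound to titanium, the (2R,3R)-tartrate delivers oxygen to the face that gives (2S,3R)-oxiranes from (Z)-allylic alcohols, and syn addition keeps C19 cis to the chain.

Step 7
Reactants: 9 epoxy alcohol
Product: 10 C19 TBS ether
Conditions: TBSCl, imidazole, DMF, 0 °C to rt
Reagents that add atoms: tert-butyldimethylsilyl chloride, CC(C)(C)[Si](C)(C)Cl
Why: Imidazole-promoted silylation of the primary alcohol installs a weakly basic ether oxygen next to the oxirane that should not compete for the Lewis acid in step 15.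

Step 8
Reactants: 10 TBS ether
Product: 11 epoxy allylic alcohol (C6–OH)
Conditions: DDQ, CH2Cl2/pH 7 buffer, 0 °C
Reagents that add atoms: none
Why: Oxidative PMB cleavage (hydride abstraction by DDQ, then hydrolysis of the oxocarbenium ion) runs under neutral conditions that leave the oxirane, silyl ether and alkene untouched.

Step 9
Reactants: 11 epoxy allylic alcohol
Product: 13 epoxy allylic bromide, via allylic mesylate 12 (not isolated)
Conditions: MsCl, Et3N, CH2Cl2, −40 °C; LiBr, THF, −40 to 0 °C
Reagents that add atoms: lithium bromide, [Li+].[Br-]; methanesulfonyl chloride, CS(=O)(=O)Cl (mesyl group of 12 only)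
Why: Mesylation followed by SN2 displacement with bromide is acid-free, so the oxirane survives and the (E)-alkene is neither transposed nor isomerised.

Step 10
Reactants: 13 epoxy allylic bromide; 14 methyl acetoacetate
Product: 16 epoxy β-keto ester, via acetoacetate dianion 15 (not isolated)
Conditions: 14, NaH, THF, 0 °C; n-BuLi, 0 °C; then 13, 0 °C; aq. quench
Reagents that add atoms: methyl acetoacetate 14, COC(=O)CC(C)=O; sodium hydride, [Na+].[H-], and n-butyllithium, [Li]CCCC (counter-ions of 15 only)
Why: In the γ-alkylation of the acetoacetate dianion the more basic terminal carbanion displaces the allylic bromide (SN2) far faster than the trisubstituted oxirane can react, forming C6–C7.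

Step 11
Reactants: 16 epoxy β-keto ester
Product: 18 (Z)-enol triflate, via sodium enolate 17 (not isolated)
Conditions: NaH, THF, 0 °C; PhNTf2, 0 °C to rt
Reagents that add atoms: N-phenylbis(trifluoromethanesulfonimide), O=S(=O)(C(F)(F)F)N(c1ccccc1)S(=O)(=O)C(F)(F)F; sodium hydride, [Na+].[H-] (sodium of 17 only)
Why: In this O-sulfonylation of a chelated enolate, sodium holds the enolate oxygen cis to the ester carbonyl, so the (Z)-enol triflate should form, and PhNTf2 releases no acid that could open the oxirane.

Step 12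
Reactants: 18 (Z)-enol triflate; 19 (trimethylsilyl)methylmagnesium chloride
Product: 20 (2Z,6E)-β-(silylmethyl) enoate
Conditions: 19 (1.5 equiv), Pd(PPh3)4 (5 mol%), THF, 0 °C to rt
Reagents that add atoms: Grignard reagent 19, C[Si](C)(C)C[Mg]Cl
Why: In the Kumada–Corriu coupling zerovalent palladium inserts into the vinylic C–OTf bond with retention, and transmetallation with the weakly nucleophilic Grignard reagent followed by reductive elimination keeps CH2SiMe3 cis to the ester, forming C8–C17.

Step 13
Reactants: 20 enoate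
Product: 21 (2Z,6E)-allylic alcohol (C11–OH)
Conditions: i-Bu2AlH (2.5 equiv), CH2Cl2, −78 °C; aq. potassium sodium tartrate
Reagents that add atoms: none
Why: 1,2-Reduction of the enoate at −78 °C leaves the oxirane, silyl ether and allylsilane intact, and the neutral work-up avoids protodesilylation.

Step 14
Reactants: 21 allylic alcohol
Product: 22 epoxy dienyl allylsilane pivalate (cyclisation precursor)
Conditions: PivCl, pyridine, DMAP (cat.), CH2Cl2, 0 °C
Reagents that add atoms: pivaloyl chloride, CC(C)(C)C(=O)Cl
Why: Acylation under basic conditions masks C11–OH as a hindered, poorly ionising ester that should not leave as an allyl cation or trap a cation in the next step.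

Step 15
Reactants: 22 epoxy dienyl allylsilane pivalate
Product: 23 3-hydroxy trans-decalin with C8=C17, C19–OTBS and C11–OPiv
Conditions: MeAlCl2 (2.5 equiv, hexanes), CH2Cl2 (high dilution), −78 °C; then H2O
Reagents that add atoms: none
Why: MeAlCl2 coordinates the oxirane oxygen and polarises the C4–O bond at the tertiary carbon, the C5=C10 alkene attacks C4 from the side opposite to oxygen, the developing tertiary C10 cation is taken by C9 of the allylsilane, and the C8 cation, stabilised by the adjacent C17–Si bond, gives up Me3Si to chloride, so the new alkene can only be C8=C17. The closest known reaction type is the Lewis acid-promoted epoxy-polyene cyclisation with allylsilane termination, which follows the Stork–Eschenmoser rule of antiperiplanar addition. Ring A closes 6-endo (both oxirane carbons and both alkene carbons end up in the ring) and ring B closes 6-endo-trig onto C10. C3 keeps its C–O bond and becomes the equatorial carbinol, C4 is inverted so that the CH2OTBS group cis to the chain on the oxirane becomes the axial C19, C5 and C10 are fixed trans by anti addition across the (E)-C5=C10 alkene in a chair–chair fold, and C9 follows from the allylsilane geometry, in which C11 lies trans to C7 and so ends equatorial, the absolute sense of the three new centres being relayed from the oxirane. The step needs opening at C4 rather than C3, Markovnikov polarity at both alkenes, chair rather than boat folding, and complete bicyclisation before the C3 oxygen, a proton loss or a hydride shift can intervene. The tertiary oxirane carbon, the trisubstituted alkenes, the strongly nucleophilic allylsilane, the weakly basic silyl ether and the poorly ionising pivalate, together with −78 °C and dilution, are what secure this.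

Step 16
Reactants: 23 3-hydroxy decalin
Product: 24 C3 TES ether
Conditions: Et3SiOTf, 2,6-lutidine, CH2Cl2, −78 to 0 °C
Reagents that add atoms: triethylsilyl triflate, CC[Si](CC)(CC)OS(=O)(=O)C(F)(F)F
Why: Silylation with the reactive silyl triflate covers the hindered equatorial C3 hydroxyl, which would otherwise be oxidised in step 18.

Step 17
Reactants: 24 C3 TES ether
Product: 25 C11 primary alcohol
Conditions: i-Bu2AlH (2.5 equiv), CH2Cl2, −78 °C; aq. potassium sodium tartrate
Reagents that add atoms: none
Why: Reductive cleavage of the pivalate avoids the strong base that hydrolysis of this hindered ester would need and leaves both silyl ethers in place.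

Step 18
Reactants: 25 C11 alcohol
Product: 26 C11 aldehyde
Conditions: Dess–Martin periodinane, CH2Cl2, 0 °C to rt; used without storage
Reagents that add atoms: none
Why: The Dess–Martin oxidation is non-basic, so the β,γ-unsaturated aldehyde should neither epimerise at C9 nor move its alkene into conjugation.

Step 19
Reactants: 26 C11 aldehyde; 27 allenylboronic acid pinacol ester
Product: 28 (11R)-homopropargylic alcohol
Conditions: 27 (1.5 equiv), (R)-TRIP (10 mol%), 4 Å MS, toluene, −20 to 0 °C; aqueous work-up
Reagents that add atoms: allenylboronate 27, C=C=CB1OC(C)(C)C(C)(C)O1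
Why: In the chiral phosphoric acid-catalysed propargylation the allenylboronate adds through a closed six-membered transition state with allenyl-to-propargyl transposition, the catalyst directs it to the Re face of C11 (also the Felkin–Anh face, anti to C9–C10) to set (11R), and any minor enantiomer carried from step 6 becomes a separable diastereomer here.

Step 20
Reactants: 28 homopropargylic alcohol
Product: 29 C11 TES ether
Conditions: Et3SiOTf, 2,6-lutidine, CH2Cl2, −78 to 0 °C
Reagents that add atoms: triethylsilyl triflate, CC[Si](CC)(CC)OS(=O)(=O)C(F)(F)F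
Why: Silylation blocks the C11 oxygen so that it can neither direct the hydroalumination of step 22 nor capture the acylpalladium of step 23 as a γ-lactone.

Step 21
Reactants: 29 terminal alkyne
Product: 31 propargylic alcohol, via lithium acetylide 30 (not isolated)
Conditions: n-BuLi, THF, −78 °C; (CH2O)n, −78 °C to rt
Reagents that add atoms: paraformaldehyde (as formaldehyde), C=O; n-butyllithium, [Li]CCCC (lithium of 30 only)
Why: Acetylide addition to formaldehyde uses the only acidic C–H in the molecule and forms C14–C15.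

Step 22
Reactants: 31 propargylic alcohol
Product: 33 (Z)-vinyl iodide, via cyclic vinylalanate 32 (not isolated)
Conditions: NaAlH2(OCH2CH2OMe)2, THF, 0 °C to rt; EtOAc; I2, THF, −78 to 0 °C
Reagents that add atoms: iodine, II; sodium bis(2-methoxyethoxy)aluminium hydride, [Na+].COCCO[AlH2-]OCCOC (sodium, aluminium and alkoxides of 32 only)
Why: Alkoxide-directed trans-hydroalumination places hydride on C14 and aluminium on C13 in a five-membered alanate, and iodinolysis with retention gives the iodide at C13 cis to C15H2OH.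

Step 23
Reactants: 33 (Z)-vinyl iodide
Product: 34 tris-silylated butenolide
Conditions: CO (1 atm), Pd(PPh3)4 (5 mol%), Et3N, THF, 50 °C
Reagents that add atoms: carbon monoxide, [C-]#[O+]
Why: In this palladium-catalysed carbonylative lactonisation zerovalent palladium adds to the C13–I bond with retention, CO inserts, and the cis C15 hydroxyl captures the acylpalladium to close the α-substituted butenolide.

Step 24
Reactants: 34 tris-silylated butenolide
Product: 35 14-deoxy-11-hydroxyandrographolide
Conditions: HF·pyridine, pyridine, THF, 0 °C to rt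
Reagents that add atoms: none
Why: Fluoride-driven desilylation in a buffered, mildly acidic medium frees the C3, C11 and C19 hydroxyls without the basic conditions that could isomerise the butenolide, and no stereocentre is touched.

## Compound list

1 | geraniol, (2E)-3,7-dimethylocta-2,6-dien-1-ol | CC(C)=CCC/C(C)=C/CO | starting material
2 | sodium geranoxide (not isolated) | [Na+].CC(C)=CCC/C(C)=C/C[O-] | intermediate
3 | geranyl 4-methoxybenzyl ether | CC(C)=CCC/C(C)=C/COCc1ccc(OC)cc1 | intermediate
4 | 6,7-epoxygeranyl PMB ether (racemic at the oxirane CH) | CC1(C)OC1CC/C(C)=C/COCc1ccc(OC)cc1 | intermediate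
5 | (4E)-6-[(4-methoxybenzyl)oxy]-4-methylhex-4-enal | O=CCC/C(C)=C/COCc1ccc(OC)cc1 | intermediate
6 | ethyl 2-[bis(2,2,2-trifluoroethoxy)phosphoryl]propanoate | CCOC(=O)C(C)P(=O)(OCC(F)(F)F)OCC(F)(F)F | starting material
7 | ethyl (2Z,6E)-8-[(4-methoxybenzyl)oxy]-2,6-dimethylocta-2,6-dienoate | CCOC(=O)/C(C)=C\CC/C(C)=C/COCc1ccc(OC)cc1 | intermediate
8 | (2Z,6E)-8-[(4-methoxybenzyl)oxy]-2,6-dimethylocta-2,6-dien-1-ol | OC/C(C)=C\CC/C(C)=C/COCc1ccc(OC)cc1 | intermediate
9 | {(2S,3R)-3-[(3E)-5-(PMB-oxy)-3-methylpent-3-enyl]-2-methyloxiran-2-yl}methanol | OC[C@]1(C)O[C@@H]1CC/C(C)=C/COCc1ccc(OC)cc1 | intermediate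
10 | TBS ether of 9 | CC(C)(C)[Si](C)(C)OC[C@]1(C)O[C@@H]1CC/C(C)=C/COCc1ccc(OC)cc1 | intermediate
11 | (2E)-5-[(2R,3S)-3-(TBS-oxymethyl)-3-methyloxiran-2-yl]-3-methylpent-2-en-1-ol | CC(C)(C)[Si](C)(C)OC[C@]1(C)O[C@@H]1CC/C(C)=C/CO | intermediate
12 | methanesulfonate of 11 (not isolated) | CC(C)(C)[Si](C)(C)OC[C@]1(C)O[C@@H]1CC/C(C)=C/COS(C)(=O)=O | intermediate
13 | allylic bromide corresponding to 11 | CC(C)(C)[Si](C)(C)OC[C@]1(C)O[C@@H]1CC/C(C)=C/CBr | intermediate
14 | methyl acetoacetate | COC(=O)CC(C)=O | starting material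
15 | sodium lithium dianion of methyl acetoacetate (not isolated) | [Na+].[Li+].[CH2-]C(=O)[CH-]C(=O)OC | intermediate
16 | methyl (6E)-9-[(2R,3S)-3-(TBS-oxymethyl)-3-methyloxiran-2-yl]-7-methyl-3-oxonon-6-enoate | CC(C)(C)[Si](C)(C)OC[C@]1(C)O[C@@H]1CC/C(C)=C/CCC(=O)CC(=O)OC | intermediate
17 | chelated (Z)-sodium enolate of 16 (not isolated) | [Na+].CC(C)(C)[Si](C)(C)OC[C@]1(C)O[C@@H]1CC/C(C)=C/CC/C([O-])=C/C(=O)OC | intermediate
18 | methyl (2Z,6E)-3-(triflyloxy)nona-2,6-dienoate derived from 16 (OTf cis to CO2Me) | CC(C)(C)[Si](C)(C)OC[C@]1(C)O[C@@H]1CC/C(C)=C/CC/C(OS(=O)(=O)C(F)(F)F)=C/C(=O)OC | intermediate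
19 | (trimethylsilyl)methylmagnesium chloride | C[Si](C)(C)C[Mg]Cl | starting material
20 | methyl (2Z,6E)-9-[(2R,3S)-3-(TBS-oxymethyl)-3-methyloxiran-2-yl]-7-methyl-3-[(trimethylsilyl)methyl]nona-2,6-dienoate | CC(C)(C)[Si](C)(C)OC[C@]1(C)O[C@@H]1CC/C(C)=C/CC/C(C[Si](C)(C)C)=C/C(=O)OC | intermediate
21 | (2Z,6E)-dien-1-ol from reduction of 20 | CC(C)(C)[Si](C)(C)OC[C@]1(C)O[C@@H]1CC/C(C)=C/CC/C(C[Si](C)(C)C)=C/CO | intermediate
22 | pivalate of 21, the (3R,4S)-epoxy dienyl allylsilane | CC(C)(C)[Si](C)(C)OC[C@]1(C)O[C@@H]1CC/C(C)=C/CC/C(C[Si](C)(C)C)=C/COC(=O)C(C)(C)C | intermediate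
23 | (3R,4R,5S,9R,10R) trans-decalin: equatorial 3-OH, 4-methyl, axial 4-CH2OTBS, 10-methyl, 8-methylene, equatorial 9-CH2OPiv | C=C1CC[C@@H]2[C@](C)(CO[Si](C)(C)C(C)(C)C)[C@H](O)CC[C@@]2(C)[C@@H]1COC(=O)C(C)(C)C | intermediate
24 | C3 TES ether of 23 | C=C1CC[C@@H]2[C@](C)(CO[Si](C)(C)C(C)(C)C)[C@H](O[Si](CC)(CC)CC)CC[C@@]2(C)[C@@H]1COC(=O)C(C)(C)C | intermediate
25 | C11 primary alcohol (3-OTES, 19-OTBS) | C=C1CC[C@@H]2[C@](C)(CO[Si](C)(C)C(C)(C)C)[C@H](O[Si](CC)(CC)CC)CC[C@@]2(C)[C@@H]1CO | intermediate
26 | C11 aldehyde (3-OTES, 19-OTBS) | C=C1CC[C@@H]2[C@](C)(CO[Si](C)(C)C(C)(C)C)[C@H](O[Si](CC)(CC)CC)CC[C@@]2(C)[C@@H]1C=O | intermediate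
27 | allenylboronic acid pinacol ester | C=C=CB1OC(C)(C)C(C)(C)O1 | starting material
28 | (11R)-homopropargylic alcohol (C11–OH, C13≡C14H) | C=C1CC[C@@H]2[C@](C)(CO[Si](C)(C)C(C)(C)C)[C@H](O[Si](CC)(CC)CC)CC[C@@]2(C)[C@@H]1[C@H](O)CC#C | intermediate
29 | C11 TES ether of 28 | C=C1CC[C@@H]2[C@](C)(CO[Si](C)(C)C(C)(C)C)[C@H](O[Si](CC)(CC)CC)CC[C@@]2(C)[C@@H]1[C@H](O[Si](CC)(CC)CC)CC#C | intermediate
30 | lithium acetylide of 29 (not isolated) | [Li+].C=C1CC[C@@H]2[C@](C)(CO[Si](C)(C)C(C)(C)C)[C@H](O[Si](CC)(CC)CC)CC[C@@]2(C)[C@@H]1[C@H](O[Si](CC)(CC)CC)CC#[C-] | intermediate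
31 | propargylic alcohol (C13≡C14–C15H2OH) | C=C1CC[C@@H]2[C@](C)(CO[Si](C)(C)C(C)(C)C)[C@H](O[Si](CC)(CC)CC)CC[C@@]2(C)[C@@H]1[C@H](O[Si](CC)(CC)CC)CC#CCO | intermediate
32 | sodium five-membered vinylalanate, Al on C13 and on O15 (not isolated) | [Na+].C=C1CC[C@@H]2[C@](C)(CO[Si](C)(C)C(C)(C)C)[C@H](O[Si](CC)(CC)CC)CC[C@@]2(C)[C@@H]1[C@H](O[Si](CC)(CC)CC)CC1=CCO[Al-]1(OCCOC)OCCOC | intermediate
33 | (13Z)-13-iodo allylic alcohol (I cis to C15H2OH) | C=C1CC[C@@H]2[C@](C)(CO[Si](C)(C)C(C)(C)C)[C@H](O[Si](CC)(CC)CC)CC[C@@]2(C)[C@@H]1[C@H](O[Si](CC)(CC)CC)C/C(I)=C/CO | intermediate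
34 | 3,11-bis-TES 19-TBS ether of the target | C=C1CC[C@@H]2[C@](C)(CO[Si](C)(C)C(C)(C)C)[C@H](O[Si](CC)(CC)CC)CC[C@@]2(C)[C@@H]1[C@H](O[Si](CC)(CC)CC)CC1=CCOC1=O | intermediate
35 | 14-deoxy-11-hydroxyandrographolide, (3R,4R,5S,9R,10R,11R) | C=C1CC[C@@H]2[C@](C)(CO)[C@H](O)CC[C@@]2(C)[C@@H]1[C@H](O)CC1=CCOC1=O | target

## Step count and risks

Total step count: 24.
Longest linear sequence: 24 steps (1 to 35).

**Step 15 (bicyclisation).**
- The cascade may stop early, through capture of the C10 cation by the C3 oxygen or proton loss after ring A.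
- The activated oxirane may rearrange by hydride shift.
- The silyl-allyl pivalate may ionise with 1,4-loss of silicon and ester.

The fallback keeps the same two bonds but changes the terminating nucleophile, so no allylsilane or allylic ester is exposed to the Lewis acid. It sets out from 16. Treatment with SnCl4 (CH2Cl2, −78 °C) lets the enol of the β-keto ester take the C10 cation at C9, a known type of polyene cyclisation terminated by a β-keto ester. This gives the bicyclic hydroxy β-keto ester F1, whose epimerisable C9 ester settles equatorial. Silylation with Et3SiCl, imidazole and DMAP gives the C3 TES ether F2. Non-basic ketone methylenation with Zn/CH2Br2/TiCl4 gives the exocyclic methylene ester F3. Reduction with i-Bu2AlH returns to the route at 25.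

**Step 19 (propargylation).**
- Addition to the hindered aldehyde may be slow. That would give time for epimerisation at C9 or drift of the alkene into conjugation.
- Facial discrimination at C11 may be insufficient.

The fallback sets out from 26 and builds C11–C12 by an auxiliary-controlled acetate aldol reaction. (R)-2-Hydroxy-1,2,2-triphenylethyl acetate is doubly deprotonated with LiN(i-Pr)2 and added to 26 at about −100 °C. This reagent gives (R)-carbinols with α-branched aldehydes, and the product is the β-hydroxy ester F4. Et3SiOTf/2,6-lutidine gives the C11 TES ether F5. i-Bu2AlH releases the auxiliary and gives the C13 primary alcohol F6. Dess–Martin oxidation gives the β-silyloxy aldehyde F7. Ohira–Bestmann homologation (dimethyl (1-diazo-2-oxopropyl)phosphonate, K2CO3, MeOH) returns to the route at 29.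

**Step 12 (Kumada–Corriu coupling).**
- Magnesium halide may open the oxirane.
- The Grignard reagent may attack the ester.
- The alkene geometry may erode.

The fallback sets out from 16 and replaces cross-coupling by conjugate addition–elimination with a magnesium-free reagent. NaH followed by ClP(O)(OEt)2 (Et2O, 0 °C) gives the (Z)-enol diethyl phosphate F8. The cuprate (Me3SiCH2)2CuLi, made from Me3SiCH2Li and CuI (Et2O, −78 to −20 °C), replaces the phosphate with retention of geometry. This returns to the route at 20.

## Further compounds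

F1 | step 15 | bicyclic hydroxy β-keto ester (8-oxo, equatorial 9-CO2Me, 3-OH, 19-OTBS; ring configuration as in 23) | O=C1CC[C@@H]2[C@](C)(CO[Si](C)(C)C(C)(C)C)[C@H](O)CC[C@@]2(C)[C@@H]1C(=O)OC
F2 | step 15 | C3 TES ether of F1 | O=C1CC[C@@H]2[C@](C)(CO[Si](C)(C)C(C)(C)C)[C@H](O[Si](CC)(CC)CC)CC[C@@]2(C)[C@@H]1C(=O)OC
F3 | step 15 | exocyclic methylene ester (C8=C17, 9-CO2Me, 3-OTES, 19-OTBS) | C=C1CC[C@@H]2[C@](C)(CO[Si](C)(C)C(C)(C)C)[C@H](O[Si](CC)(CC)CC)CC[C@@]2(C)[C@@H]1C(=O)OC
F4 | step 19 | (11R)-β-hydroxy ester of (R)-1,1,2-triphenylethane-1,2-diol | C=C1CC[C@@H]2[C@](C)(CO[Si](C)(C)C(C)(C)C)[C@H](O[Si](CC)(CC)CC)CC[C@@]2(C)[C@@H]1[C@H](O)CC(=O)O[C@H](c1ccccc1)C(O)(c1ccccc1)c1ccccc1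
F5 | step 19 | C11 TES ether of F4 | C=C1CC[C@@H]2[C@](C)(CO[Si](C)(C)C(C)(C)C)[C@H](O[Si](CC)(CC)CC)CC[C@@]2(C)[C@@H]1[C@H](O[Si](CC)(CC)CC)CC(=O)O[C@H](c1ccccc1)C(O)(c1ccccc1)c1ccccc1
F6 | step 19 | C13 primary alcohol (11-OTES) | C=C1CC[C@@H]2[C@](C)(CO[Si](C)(C)C(C)(C)C)[C@H](O[Si](CC)(CC)CC)CC[C@@]2(C)[C@@H]1[C@H](O[Si](CC)(CC)CC)CCO
F7 | step 19 | C13 aldehyde (11-OTES) | C=C1CC[C@@H]2[C@](C)(CO[Si](C)(C)C(C)(C)C)[C@H](O[Si](CC)(CC)CC)CC[C@@]2(C)[C@@H]1[C@H](O[Si](CC)(CC)CC)CC=O
F8 | step 12 | (Z)-enol diethyl phosphate of 16 | CC(C)(C)[Si](C)(C)OC[C@]1(C)O[C@@H]1CC/C(C)=C/CC/C(OP(=O)(OCC)OCC)=C/C(=O)OC
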